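Numbering: 1-oxaspiro[4.4]nonane; ring B = furanone (O1, C2–C4, spiro C5), ring A = cyclopentenone (C5–C9). The retrosynthesis cuts the benzyl ether, then C5–C6 and C7=C8 of ring A together, then the acyl–ylide bond C8–C9, then ring B (O1–C2 and C4–C5).
Enabling feature: C6 (tertiary α-hydroxy ester) with its enol-ether neighbour C7 is a hidden dimethyl mesoxalate (keto carbon plus two ester arms); C5 is C2 of an aromatic 2-acyl-3-hydroxyfuran; C7(OMe)=C8(OMe)–C9=O is the retron of an ester Wittig reaction with an α-methoxy acyl ylide.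
Forward: ring B is built first as a flat 3-hydroxyfuran-2-carboxylate, its ester becomes the acyl ylide, and ring A is closed around C5 by a dearomative aldol/ester-Wittig [3+2] annulation with dimethyl mesoxalate; debenzylation ends the route.
Helpers: Ph3P on C8 (leaves as Ph3P=O in the key step), a silyl group on the furan oxygen (steps 3 to 5), a benzyl group on the phenol (steps 1 to 7).
Stereochemistry: C5 (S) from the organocatalysed aldol step; C6 (R) from the choice between the two ester groups of the mesoxalate unit in the Wittig closure, steered by the Ph3P group and the free C6–OH.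

Key step: step 6

Assumption: the sense of induction of the cinchona squaramide in the aldol step is taken to give (S) at the spiro carbon with the quinidine-derived catalyst; if the opposite sense is found, the quinine-derived pseudoenantiomer is used in its place.

Step 1
Reactants: 1 1-(benzyloxy)-4-ethynylbenzene
Product: 3 methyl 3-[4-(benzyloxy)phenyl]prop-2-ynoate, via lithium acetylide 2 (not isolated)
Conditions: n-BuLi, THF, −78 °C; then ClCO2Me, −78 °C to 0 °C
Reagents that add atoms: methyl chloroformate, COC(=O)Cl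
Why: Deprotonation of the terminal alkyne and C-acylation of the resulting lithium acetylide by the chloroformate is a standard alkynoate synthesis that forms no stereocentre.

Step 2
Reactants: 3 methyl 3-[4-(benzyloxy)phenyl]prop-2-ynoate; 4 methyl glycolate (methyl 2-hydroxyacetate)
Product: 6 methyl 5-[4-(benzyloxy)phenyl]-3-hydroxyfuran-2-carboxylate, via Z-configured oxa-Michael adduct 5 (not isolated)
Conditions: KOtBu (2.2 equiv), THF, 0 °C to rt; then aq. HCl
Reagents that add atoms: none
Why: A Fiesselmann-type furan synthesis is expected in which oxa-Michael addition of the glycolate alkoxide to the ynoate gives the Z-configured adduct, Dieckmann condensation of the glycolate methylene onto the acrylate ester closes ring B and enolisation delivers the aromatic 3-hydroxyfuran; no stereocentre is formed.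

Step 3
Reactants: 6 methyl 5-[4-(benzyloxy)phenyl]-3-hydroxyfuran-2-carboxylate
Product: 7 methyl 5-[4-(benzyloxy)phenyl]-3-{[tri(propan-2-yl)silyl]oxy}furan-2-carboxylate
Conditions: TIPSOTf, 2,6-lutidine, CH2Cl2, 0 °C
Reagents that add atoms: tri(propan-2-yl)silyl trifluoromethanesulfonate (TIPSOTf), CC(C)[Si](OS(=O)(=O)C(F)(F)F)(C(C)C)C(C)C
Why: Silyl ether formation at the acidic enol-type hydroxyl removes the proton that would turn the ester into an unreactive vinylogous carboxylate under the basic conditions of the next step.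

Step 4
Reactants: 7 methyl 5-[4-(benzyloxy)phenyl]-3-{[tri(propan-2-yl)silyl]oxy}furan-2-carboxylate; 8 (methoxymethyl)triphenylphosphonium chloride
Product: 10 1-{5-[4-(benzyloxy)phenyl]-3-{[tri(propan-2-yl)silyl]oxy}furan-2-yl}-2-methoxy-2-(triphenyl-λ5-phosphanylidene)ethan-1-one, via methoxymethylidene ylide 9 (not isolated)
Conditions: 8 (1.5 equiv), KN(SiMe3)2 (1.45 equiv), THF, 0 °C; then 7, −78 °C to rt
Reagents that add atoms: none
Why: C-acylation of a non-stabilised phosphorus ylide by an ester, with the expelled methoxide serving as base for the transylidation, is the classical route to acyl-stabilised ylides and installs C8 with its methoxy group and the phosphorus activating group in one step without forming a stereocentre.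

Step 5
Reactants: 10 1-{5-[4-(benzyloxy)phenyl]-3-{[tri(propan-2-yl)silyl]oxy}furan-2-yl}-2-methoxy-2-(triphenyl-λ5-phosphanylidene)ethan-1-one
Product: 11 1-{5-[4-(benzyloxy)phenyl]-3-hydroxyfuran-2-yl}-2-methoxy-2-(triphenyl-λ5-phosphanylidene)ethan-1-one
Conditions: Bu4NF, AcOH, THF, 0 °C
Reagents that add atoms: none
Why: Fluoride-mediated cleavage of the silyl enol ether under acetic acid buffering should free the 3-hydroxyfuran, the carbon nucleophile of the key step, while the weakly basic acyl-stabilised ylide survives.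

Step 6
Reactants: 11 1-{5-[4-(benzyloxy)phenyl]-3-hydroxyfuran-2-yl}-2-methoxy-2-(triphenyl-λ5-phosphanylidene)ethan-1-one; 12 dimethyl 2-oxopropanedioate (dimethyl mesoxalate)
Product: 14 methyl (5S,6R)-2-[4-(benzyloxy)phenyl]-6-hydroxy-7,8-dimethoxy-4,9-dioxo-1-oxaspiro[4.4]nona-2,7-diene-6-carboxylate, via aldol adduct 13 (not isolated)
Conditions: 12 (1.0 equiv), quinidine-derived 3,5-bis(trifluoromethyl)phenyl squaramide (10 mol %), 4 Å MS, toluene, −40 °C; then PhCO2H (20 mol %), 70 °C
Reagents that add atoms: none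
Why: Proposed new method: under general-base and hydrogen-bond activation by the squaramide the enol carbon C2 of the 3-hydroxyfuran 11 (the future spiro carbon C5) should add to the keto group of 12, which dearomatises ring B and gives the tertiary alcohol 13 (bond C5–C6); on warming, the ylide carbon C8 should attack one ester carbonyl of the hydroxymalonate unit and the four-membered P–O adduct should collapse to Ph3P=O and the enol ether, which keeps the ester methoxy group on C7 (bond C7=C8). The closest known reaction types are the bifunctional amine–squaramide-catalysed aldol addition of cyclic 1,3-dicarbonyl-type pronucleophiles (for example 2-substituted benzofuran-3(2H)-ones) to activated ketones such as α-keto esters, and the domino addition/intramolecular Wittig olefination of an ester carbonyl by which α-hydroxy esters and ketenylidenetriphenylphosphorane give tetronates; their union into a carbocyclic [3+2] annulation of a 1,3-carbon bis-nucleophile with a vicinal tricarbonyl compound has not been shown. Ring A is closed in the 5-exo-trig mode at the ester C=O with the ylide carbonyl inside the new ring, the same topology as in tetronate formation. C5 is controlled by the catalyst, which selects one face of the planar furan enol; C6 is controlled by the substrate in the Wittig closure, where the Ph3P group and the attacked ester oxygen occupy one face of the nascent ring, and this face should be the one that bears the small ring oxygen O1 on C5 and the free C6–OH (hydrogen-bonded to the attacked ester oxygen), so that the ester syn to the C4 carbonyl stays as the spectator CO2Me. The step needs attack on the mesoxalate ketone by the furan carbon and not by the ylide carbon, which the fully substituted, acyl-stabilised and therefore sluggish ylide carbon, one equivalent of 12 and the low temperature should secure, and it needs an aldol adduct that does not revert, which the aprotic medium and the weak basicity of the ylide (it cannot ionise the tertiary alcohol) should secure.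

Step 7
Reactants: 14 methyl (5S,6R)-2-[4-(benzyloxy)phenyl]-6-hydroxy-7,8-dimethoxy-4,9-dioxo-1-oxaspiro[4.4]nona-2,7-diene-6-carboxylate
Product: 15 methyl (5S,6R)-6-hydroxy-2-(4-hydroxyphenyl)-7,8-dimethoxy-4,9-dioxo-1-oxaspiro[4.4]nona-2,7-diene-6-carboxylate
Conditions: H2 (1 atm), Pd/C (10 wt %), EtOAc, rt
Reagents that add atoms: none
Why: Hydrogenolysis of the aryl benzyl ether under neutral conditions should be much faster than reduction of the tetrasubstituted enol-ether double bond of ring A or of the β-aryl vinylogous-ester double bond of ring B (compare debenzylation of benzyl-protected flavones) and cannot affect the two quaternary stereocentres.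

Compound list
1 | 1-(benzyloxy)-4-ethynylbenzene | C#Cc1ccc(OCc2ccccc2)cc1 | starting material
2 | lithium [4-(benzyloxy)phenyl]ethynide | [Li]C#Cc1ccc(OCc2ccccc2)cc1 | intermediate
3 | methyl 3-[4-(benzyloxy)phenyl]prop-2-ynoate | COC(=O)C#Cc1ccc(OCc2ccccc2)cc1 | intermediate
4 | methyl glycolate (methyl 2-hydroxyacetate) | COC(=O)CO | starting material
5 | methyl (2Z)-3-[4-(benzyloxy)phenyl]-3-(2-methoxy-2-oxoethoxy)prop-2-enoate | COC(=O)CO/C(=C\C(=O)OC)c1ccc(OCc2ccccc2)cc1 | intermediate
6 | methyl 5-[4-(benzyloxy)phenyl]-3-hydroxyfuran-2-carboxylate | COC(=O)c1oc(-c2ccc(OCc3ccccc3)cc2)cc1O | intermediate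
7 | methyl 5-[4-(benzyloxy)phenyl]-3-{[tri(propan-2-yl)silyl]oxy}furan-2-carboxylate | COC(=O)c1oc(-c2ccc(OCc3ccccc3)cc2)cc1O[Si](C(C)C)(C(C)C)C(C)C | intermediate
8 | (methoxymethyl)triphenylphosphonium chloride | COC[P+](c1ccccc1)(c1ccccc1)c1ccccc1.[Cl-] | starting material
9 | (methoxymethylidene)triphenyl-λ5-phosphane | COC=P(c1ccccc1)(c1ccccc1)c1ccccc1 | intermediate
10 | 1-{5-[4-(benzyloxy)phenyl]-3-{[tri(propan-2-yl)silyl]oxy}furan-2-yl}-2-methoxy-2-(triphenyl-λ5-phosphanylidene)ethan-1-one | COC(=P(c1ccccc1)(c1ccccc1)c1ccccc1)C(=O)c1oc(-c2ccc(OCc3ccccc3)cc2)cc1O[Si](C(C)C)(C(C)C)C(C)C | intermediate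
11 | 1-{5-[4-(benzyloxy)phenyl]-3-hydroxyfuran-2-yl}-2-methoxy-2-(triphenyl-λ5-phosphanylidene)ethan-1-one | COC(=P(c1ccccc1)(c1ccccc1)c1ccccc1)C(=O)c1oc(-c2ccc(OCc3ccccc3)cc2)cc1O | intermediate
12 | dimethyl 2-oxopropanedioate (dimethyl mesoxalate) | COC(=O)C(=O)C(=O)OC | starting material
13 | dimethyl 2-{(2S)-5-[4-(benzyloxy)phenyl]-2-[2-methoxy-2-(triphenyl-λ5-phosphanylidene)acetyl]-3-oxo-2,3-dihydrofuran-2-yl}-2-hydroxypropanedioate | COC(=O)C(O)(C(=O)OC)[C@]1(C(=O)C(OC)=P(c2ccccc2)(c2ccccc2)c2ccccc2)OC(c2ccc(OCc3ccccc3)cc2)=CC1=O | intermediate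
14 | methyl (5S,6R)-2-[4-(benzyloxy)phenyl]-6-hydroxy-7,8-dimethoxy-4,9-dioxo-1-oxaspiro[4.4]nona-2,7-diene-6-carboxylate | COC(=O)[C@@]1(O)C(OC)=C(OC)C(=O)[C@]12OC(c1ccc(OCc3ccccc3)cc1)=CC2=O | intermediate
15 | methyl (5S,6R)-6-hydroxy-2-(4-hydroxyphenyl)-7,8-dimethoxy-4,9-dioxo-1-oxaspiro[4.4]nona-2,7-diene-6-carboxylate | COC(=O)[C@@]1(O)C(OC)=C(OC)C(=O)[C@]12OC(c1ccc(O)cc1)=CC2=O | target

Total step count: 7
Longest linear sequence: 7 steps (1 to 15)

Steps most likely to fail

Step 6 (Proposed new method). The ester olefination by the hindered, acyl-stabilised ylide may be too slow. The ylide carbon may instead olefinate the mesoxalate ketone. Thermal retro-aldol before ring closure may erode enantiopurity. Discrimination between the two ester groups may be poor. The fallback uses known reaction types only and replaces the Wittig closure by a Dieckmann closure; it sets out from 11 and comes back to the route at 14. Alkaline hydrolysis of the acyl ylide (NaOH, aq. MeOH, 60 °C) should give 1-{5-[4-(benzyloxy)phenyl]-3-hydroxyfuran-2-yl}-2-methoxyethan-1-one F1. The same squaramide-catalysed aldol addition to 12 should give dimethyl 2-{(2S)-5-[4-(benzyloxy)phenyl]-2-(2-methoxyacetyl)-3-oxo-2,3-dihydrofuran-2-yl}-2-hydroxypropanedioate F2. Silylation (TESOTf, 2,6-lutidine) should give dimethyl 2-{(2S)-5-[4-(benzyloxy)phenyl]-2-(2-methoxyacetyl)-3-oxo-2,3-dihydrofuran-2-yl}-2-[(triethylsilyl)oxy]propanedioate F3, in which retro-aldol is blocked. Dieckmann condensation of the methoxymethyl ketone enolate onto one ester group (LiN(SiMe3)2, THF, −78 to 50 °C, then mild acid) should give the enolised dione methyl (5S,6R)-2-[4-(benzyloxy)phenyl]-7-hydroxy-8-methoxy-4,9-dioxo-6-[(triethylsilyl)oxy]-1-oxaspiro[4.4]nona-2,7-diene-6-carboxylate F4. O-methylation of this vinylogous acid (TMSCHN2, MeOH/toluene) should give methyl (5S,6R)-2-[4-(benzyloxy)phenyl]-7,8-dimethoxy-4,9-dioxo-6-[(triethylsilyl)oxy]-1-oxaspiro[4.4]nona-2,7-diene-6-carboxylate F5. Regioselectivity of the methylation and C6 selectivity of the Dieckmann closure are the weak points of this fallback and would be settled by chromatography. HF·pyridine then removes the silyl group and gives 14.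

Step 4. The hindered, electron-rich heteroaryl ester may acylate the thermally labile methoxymethylide too slowly. Methoxide set free may also strip the silyl group, which turns remaining ester into the unreactive enolate. The fallback changes the acyl donor and the order of events; it sets out from 7 and comes back at 10. Neutral ester cleavage (Me3SnOH, 1,2-dichloroethane, 80 °C) should give 5-[4-(benzyloxy)phenyl]-3-{[tri(propan-2-yl)silyl]oxy}furan-2-carboxylic acid F6. Oxalyl chloride with catalytic DMF should give 5-[4-(benzyloxy)phenyl]-3-{[tri(propan-2-yl)silyl]oxy}furan-2-carbonyl chloride F7. Addition of F7 to two equivalents of ylide 9 at −78 °C (acylation, then transylidation by the second equivalent) should give 10.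

Step 7. The C2=C3 double bond of ring B may be over-reduced, or slow hydrogenolysis may force long exposure of the retro-aldol-prone product to the catalyst. The fallback moves the debenzylation in front of the key event, so that the annulation becomes the last step; it sets out from 6 and comes back at 15. Hydrogenolysis of the robust furan ester (H2, Pd/C, EtOAc) should give methyl 3-hydroxy-5-(4-hydroxyphenyl)furan-2-carboxylate F8. Double silylation (TIPSOTf, 2.5 equiv, 2,6-lutidine) should give methyl 3-{[tri(propan-2-yl)silyl]oxy}-5-(4-{[tri(propan-2-yl)silyl]oxy}phenyl)furan-2-carboxylate F9. Acylation of ylide 9 as in step 4 should give 2-methoxy-1-[3-{[tri(propan-2-yl)silyl]oxy}-5-(4-{[tri(propan-2-yl)silyl]oxy}phenyl)furan-2-yl]-2-(triphenyl-λ5-phosphanylidene)ethan-1-one F10. Bu4NF/AcOH should remove both silyl groups and give 1-[3-hydroxy-5-(4-hydroxyphenyl)furan-2-yl]-2-methoxy-2-(triphenyl-λ5-phosphanylidene)ethan-1-one F11. The conditions of step 6 with 12 should then lead, through dimethyl 2-hydroxy-2-{(2S)-5-(4-hydroxyphenyl)-2-[2-methoxy-2-(triphenyl-λ5-phosphanylidene)acetyl]-3-oxo-2,3-dihydrofuran-2-yl}propanedioate F12, directly to 15.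

Further compounds
F1 | step 6 | 1-{5-[4-(benzyloxy)phenyl]-3-hydroxyfuran-2-yl}-2-methoxyethan-1-one | COCC(=O)c1oc(-c2ccc(OCc3ccccc3)cc2)cc1O
F2 | step 6 | dimethyl 2-{(2S)-5-[4-(benzyloxy)phenyl]-2-(2-methoxyacetyl)-3-oxo-2,3-dihydrofuran-2-yl}-2-hydroxypropanedioate | COC(=O)C(O)(C(=O)OC)[C@]1(C(=O)COC)OC(c2ccc(OCc3ccccc3)cc2)=CC1=O
F3 | step 6 | dimethyl 2-{(2S)-5-[4-(benzyloxy)phenyl]-2-(2-methoxyacetyl)-3-oxo-2,3-dihydrofuran-2-yl}-2-[(triethylsilyl)oxy]propanedioate | COC(=O)C(O[Si](CC)(CC)CC)(C(=O)OC)[C@]1(C(=O)COC)OC(c2ccc(OCc3ccccc3)cc2)=CC1=O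
F4 | step 6 | methyl (5S,6R)-2-[4-(benzyloxy)phenyl]-7-hydroxy-8-methoxy-4,9-dioxo-6-[(triethylsilyl)oxy]-1-oxaspiro[4.4]nona-2,7-diene-6-carboxylate | COC(=O)[C@@]1(O[Si](CC)(CC)CC)C(O)=C(OC)C(=O)[C@]12OC(c1ccc(OCc3ccccc3)cc1)=CC2=O
F5 | step 6 | methyl (5S,6R)-2-[4-(benzyloxy)phenyl]-7,8-dimethoxy-4,9-dioxo-6-[(triethylsilyl)oxy]-1-oxaspiro[4.4]nona-2,7-diene-6-carboxylate | COC(=O)[C@@]1(O[Si](CC)(CC)CC)C(OC)=C(OC)C(=O)[C@]12OC(c1ccc(OCc3ccccc3)cc1)=CC2=O
F6 | step 4 | 5-[4-(benzyloxy)phenyl]-3-{[tri(propan-2-yl)silyl]oxy}furan-2-carboxylic acid | OC(=O)c1oc(-c2ccc(OCc3ccccc3)cc2)cc1O[Si](C(C)C)(C(C)C)C(C)C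
F7 | step 4 | 5-[4-(benzyloxy)phenyl]-3-{[tri(propan-2-yl)silyl]oxy}furan-2-carbonyl chloride | ClC(=O)c1oc(-c2ccc(OCc3ccccc3)cc2)cc1O[Si](C(C)C)(C(C)C)C(C)C
F8 | step 7 | methyl 3-hydroxy-5-(4-hydroxyphenyl)furan-2-carboxylate | COC(=O)c1oc(-c2ccc(O)cc2)cc1O
F9 | step 7 | methyl 3-{[tri(propan-2-yl)silyl]oxy}-5-(4-{[tri(propan-2-yl)silyl]oxy}phenyl)furan-2-carboxylate | COC(=O)c1oc(-c2ccc(O[Si](C(C)C)(C(C)C)C(C)C)cc2)cc1O[Si](C(C)C)(C(C)C)C(C)C
F10 | step 7 | 2-methoxy-1-[3-{[tri(propan-2-yl)silyl]oxy}-5-(4-{[tri(propan-2-yl)silyl]oxy}phenyl)furan-2-yl]-2-(triphenyl-λ5-phosphanylidene)ethan-1-one | COC(=P(c1ccccc1)(c1ccccc1)c1ccccc1)C(=O)c1oc(-c2ccc(O[Si](C(C)C)(C(C)C)C(C)C)cc2)cc1O[Si](C(C)C)(C(C)C)C(C)C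
F11 | step 7 | 1-[3-hydroxy-5-(4-hydroxyphenyl)furan-2-yl]-2-methoxy-2-(triphenyl-λ5-phosphanylidene)ethan-1-one | COC(=P(c1ccccc1)(c1ccccc1)c1ccccc1)C(=O)c1oc(-c2ccc(O)cc2)cc1O
F12 | step 7 | dimethyl 2-hydroxy-2-{(2S)-5-(4-hydroxyphenyl)-2-[2-methoxy-2-(triphenyl-λ5-phosphanylidene)acetyl]-3-oxo-2,3-dihydrofuran-2-yl}propanedioate | COC(=O)C(O)(C(=O)OC)[C@]1(C(=O)C(OC)=P(c2ccccc2)(c2ccccc2)c2ccccc2)OC(c2ccc(O)cc2)=CC1=O
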